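**Remark on the chemistry (assumptions).** The target is treated as the H-bonded enol tautomer drawn in its SMILES; tautomers of the enolised tricarbonyl system count as one compound. Commercial (+)-limonene 1,2-oxide is taken as the (4R) cis/trans mixture. The enantiomer of the alkaloid (step 3) and of the bisphosphine (step 4) is the one that delivers the stated configuration; the pseudo-enantiomer or enantiomer would be used if the sense of induction turned out opposite.

**Locants.** Target 21 uses chromene numbering (O1, C2, C3, C4, C4a, C5–C8, C8a). The tricyclic intermediates 6–8, 16, 19 and 20 use benzo[1,2-b:3,4-b']dipyran numbering: C4 is the propyl methine, O5/C5 becomes the C7 ketone of 21, C6 becomes C8 of 21, and C8/C9 are C2/C3 of 21. C2′ is the methine of the C10 side chain.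

## Analysis of the target

Compound 21 is a dearomatised acylphloroglucinol: a cis-2,3-dimethylchroman-4-one (O1, C2, C3, C4) fused through C4a/C8a to a cyclohexadienone ring (C4a, C5, C6, C7, C8, C8a). C8 is an all-carbon quaternary stereocentre carrying a prenyl group and a 2-isopropenyl-5-methylhex-5-enyl group. C6 carries a hexanoic acid chain through its propyl-bearing methine, C5 is an enol OH hydrogen-bonded to C4=O, and C7 is a ketone. The five stereocentres fall into three mutually insulated sets: C2/C3 (2R,3S, cis), the propyl methine (S), and C8 (R) with C2′ (R). The propyl methine is 1,4 to C8 across the C7 carbonyl; C2′ is 1,3 to C8 but sits in a freely rotating chain.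

Sensitive features:
- The cis-chromanone is the less stable isomer and can epimerise at C3 by enolisation or retro-oxa-Michael opening.
- Three electron-rich alkenes sit next to enol and acid functions and would cyclise to chromans under strong acid.
- The vinylogous acid and the carboxylic acid can lactonise.

The central difficulty is C8. Its two substituents are both CH2–alkyl groups, so no reagent that approaches the ring can tell them apart; the centre has to be set by face-selective delivery of one group onto a carbon that already carries the other. Of the two groups only prenyl is allylic, so the homoallylic C10 chain cannot arrive by allylic alkylation or sigmatropic shift.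

The structure offers one handle. The C6 acid chain and the C5 oxygen can be tied into a dihydrocoumarin lactone. Its propyl group is then forced pseudoaxial next to the C7 oxygen, which is the atom from which a prenyl group can be passed to C8.

## Retrosynthetic reasoning

**21 ⇒ 20 (C–O cleavage).** The carboxylic acid and the C5 enol of 21 are the two halves of an enol lactone. Closing it gives 20, a vinylogous anhydride that opens on mild hydrolysis. The same ring protects both acidic groups through the whole route and serves as the stereochemical template for the step before.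

**20 ⇒ 19 (key disconnection, C6–CH2 bond of the prenyl group).** The quaternary carbon is cut at its prenyl group and the group is moved back onto the neighbouring oxygen as a 1,1-dimethylallyl ether. The cut is made here for three reasons:
- Prenyl is the only one of the two substituents that a [3,3] shift can deliver.
- The oxygen that carries it ends as the C7 ketone of 21, exactly what a Claisen rearrangement produces.
- That oxygen is peri to the propyl stereocentre of the dihydrocoumarin, so the face of delivery can be relayed from C4.

The forward step must dearomatise a hexasubstituted arene, choose C6 over C4a, and choose one face. The precursor 19 is a flat aromatic tricycle without the quaternary centre.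

**19 ⇒ 16 + 18 (O–C bond).** The tertiary allyl ether is made from the single free phenol of 16 and the allyl carbonate 18 by palladium-catalysed etherification under near-neutral conditions. This avoids the bases that would endanger the cis-chromanone and the aryl lactone.

**16 ⇒ 8 + 14 (C(sp2)–C(sp3) bond).** The C10 chain is attached at the last free ring position through aryl iodide 8 and the primary alkyl iodide 14 (as its organozinc 15). The chain stereocentre is β to the ring and is not touched by the coupling.

**14 ⇒ 12 ⇒ 11 ⇒ 10 ⇒ 9 (chiral pool).** C4 of the terpene epoxide 9 already carries the isopropenyl group and two arms of the right length, provided that ring carbon C2 is excised. Ring cleavage gives 10, oxidation 11, methylenation 12, and decarboxylative iodination 14. The stereocentre is bought and never touched.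

**8 ⇒ 7 ⇒ 6.** Iodination is trivial because only one ring position is free. The propyl stereocentre is set by ligand-controlled conjugate reduction of the coumarin 6. The reduction is placed after the chromanone is closed, since the enone of 5 would compete, and before any isolated alkene is present.

**6 ⇒ 5 ⇒ 3 ⇒ 1 + 2.** The cis-chromanone comes from a catalytic asymmetric intramolecular oxa-Michael addition of 5. Compound 5 comes from C8 acylation of coumarin 3 with 4, and 3 from a condensation of 1 and 2. Building the coumarin first matters: it fixes the lactone on the oxygen next to the acyl-bearing carbon. That leaves the oxygen next to the future quaternary carbon free for the allyl group and keeps the regiochemistry rigid until the acylation is done.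

## Alternatives that were turned down

**Alternative 1:** the textbook route. Disconnection: the C8–prenyl bond by intermolecular dearomative C-alkylation of the open-chain aromatic acid A1 (base and an allylic halide, or palladium and an allyl carbonate). Turned down because:
- Nothing in A1 controls the face. The acid chain rotates freely, its propyl and carboxymethyl arms are of similar size, and the reacting carbon is 1,4 to that centre, so both configurations at the quaternary carbon are expected. The two diastereomers would differ only in remote relationships.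
- Three nucleophilic sites compete (two phenol oxygens and the acid-bearing ring carbon), under basic conditions that also threaten the cis-chromanone.
- A1 costs the same steps as 16 plus a lactone opening, so nothing is saved.

**Alternative 2:** a para-Claisen/Cope cascade. Disconnection: the same C–C bond, but from the O-prenyl ether A2 of the regioisomeric lactone (lactone on the oxygen next to the future quaternary carbon, prenyl on the chelated oxygen). Forward step: [3,3] shift to the ring-fusion carbon, then a second [3,3] shift to the para carbon. It is attractive because A2 needs only a simple prenyl ether. Turned down on stereochemical grounds: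
- With the lactone on that oxygen the pseudoaxial (S)-propyl group lies on the other face of the ring. A first shift anti to propyl followed by a suprafacial second shift would place prenyl on the face that gives the C8 epimer A3.
- The first shift must build a quaternary carbon directly beside the propyl methine, and it competes with a shift to the acyl-bearing carbon, which has no control element.
- Alkylating the chelated hydroxyl needs base.

**Alternative 3:** desymmetrisation of a gem-diprenyl compound. Disconnection: the C2′–C3′ bond of the C10 chain. The key intermediate A4 carries two identical prenyl groups, so C8 is not yet a stereocentre and A4 is easy to make. A Lewis-acid-promoted ene reaction of one prenyl group with an enone enophile would create C8 and C2′ together and give ketone A5; methylenation would finish. Turned down because: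
- Two diastereotopic prenyl groups and two alkene faces give four products, and every existing stereocentre is at least four bonds from the reacting alkene.
- The stoichiometric alkylaluminium Lewis acid is not compatible with the vinylogous acid, the carboxylic acid and the cis-chromanone.
- The final methylenation would need a basic ylide on the finished, base-sensitive skeleton.

Key step: step 13

## Route

Step 1
Reactants: 1 phloroglucinol (benzene-1,3,5-triol); 2 ethyl 3-oxohexanoate
Product: 3 5,7-dihydroxy-4-propyl-2H-chromen-2-one
Conditions: conc. H2SO4, 0 °C to rt (or CF3SO3H, rt)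
Reagents that add atoms: none
Why: Pechmann condensation (transesterification, intramolecular hydroxyalkylation, dehydration); the symmetric triphenol allows only one product, and all strong-acid chemistry is finished before any acid-sensitive alkene is present.

Step 2
Reactants: 3 5,7-dihydroxy-4-propyl-2H-chromen-2-one; 4 (E)-2-methylbut-2-enoyl chloride (tigloyl chloride)
Product: 5 5,7-dihydroxy-8-[(2E)-2-methylbut-2-enoyl]-4-propyl-2H-chromen-2-one
Conditions: AlCl3 (3 equiv), ClCH2CH2Cl/PhNO2, 0 °C to rt, short time; cold 1 M HCl
Reagents that add atoms: none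
Why: Friedel–Crafts C-acylation; 5,7-dihydroxy-4-alkylcoumarins are acylated preferentially at C8, which puts the acyl group between the lactone oxygen and the 7-OH as the plan requires; low temperature and short contact should keep the enone from closing to racemic chromanone.

Step 3
Reactants: 5 5,7-dihydroxy-8-[(2E)-2-methylbut-2-enoyl]-4-propyl-2H-chromen-2-one
Product: 6 (8R,9S)-5-hydroxy-8,9-dimethyl-4-propyl-8,9-dihydro-2H,10H-benzo[1,2-b:3,4-b']dipyran-2,10-dione
Conditions: (−)-quinine (10–20 mol %), chlorobenzene, 10–15 °C
Reagents that add atoms: none
Why: cinchona-alkaloid-catalysed intramolecular oxa-Michael addition of the chelated 7-OH to the tigloyl enone, a reaction type known for 2,3-dimethylchromanones of this coumarin series; the catalyst selects the enone face (O–CH centre, 8R) and kinetic protonation of the enol should give the cis methyl group (9S); the weak base and low temperature are chosen so that the cis product does not equilibrate to trans.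

Step 4
Reactants: 6 (8R,9S)-5-hydroxy-8,9-dimethyl-4-propyl-8,9-dihydro-2H,10H-benzo[1,2-b:3,4-b']dipyran-2,10-dione
Product: 7 (4S,8R,9S)-5-hydroxy-8,9-dimethyl-4-propyl-3,4,8,9-tetrahydro-2H,10H-benzo[1,2-b:3,4-b']dipyran-2,10-dione
Conditions: Cu(OAc)2·H2O (5 mol %), (R)-DTBM-SEGPHOS (5.5 mol %), (EtO)2MeSiH (4 equiv), t-BuOH (2 equiv), toluene, 0 °C to rt; aq. NH4F
Reagents that add atoms: none
Why: ligand-controlled copper hydride 1,4-reduction of the coumarin C3=C4 bond (asymmetric conjugate reduction of coumarins is a known reaction type); hydride goes to C4 and sets the propyl stereocentre (4S), the aryl silyl ether formed in situ is cleaved on work-up, and the base-free conditions should leave the cis-chromanone alone; the peri-substituted vinylogous-ester ketone should react more slowly than the enoate.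

Step 5
Reactants: 7 (4S,8R,9S)-5-hydroxy-8,9-dimethyl-4-propyl-3,4,8,9-tetrahydro-2H,10H-benzo[1,2-b:3,4-b']dipyran-2,10-dione
Product: 8 (4S,8R,9S)-5-hydroxy-6-iodo-8,9-dimethyl-4-propyl-3,4,8,9-tetrahydro-2H,10H-benzo[1,2-b:3,4-b']dipyran-2,10-dione
Conditions: N-iodosuccinimide (1.05 equiv), MeCN, 0 °C, dark
Reagents that add atoms: N-iodosuccinimide, O=C1CCC(=O)N1I
Why: electrophilic aromatic iodination at the only free ring position, ortho to the free phenol and flanked by two oxygen-bearing carbons; neutral conditions, no stereocentre involved.

Step 6
Reactants: 9 (4R)-limonene 1,2-oxide [(+)-limonene oxide, cis/trans mixture]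
Product: 10 (3R)-6-oxo-3-(prop-1-en-2-yl)heptanal
Conditions: H5IO6 (1.2 equiv), THF/H2O, 0 °C to rt
Reagents that add atoms: water, O
Why: one-pot epoxide hydrolysis and periodate glycol cleavage, known for this epoxide; both epoxide diastereomers converge, the 1,1-disubstituted alkene is inert and the stereocentre (C4 of 9) is not involved.

Step 7
Reactants: 10 (3R)-6-oxo-3-(prop-1-en-2-yl)heptanal
Product: 11 (3R)-6-oxo-3-(prop-1-en-2-yl)heptanoic acid
Conditions: NaClO2, NaH2PO4, 2-methylbut-2-ene (10 equiv), t-BuOH/H2O, 0 °C to rt
Reagents that add atoms: sodium chlorite, [Na+].[O-]Cl=O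
Why: Pinnick oxidation, chemoselective for the aldehyde; the alkene scavenger protects the isopropenyl group from hypochlorous acid.

Step 8
Reactants: 11 (3R)-6-oxo-3-(prop-1-en-2-yl)heptanoic acid
Product: 12 (3R)-6-methyl-3-(prop-1-en-2-yl)hept-6-enoic acid
Conditions: Ph3PCH3Br (2.5 equiv), KOt-Bu (3.5 equiv), THF, 0 °C to rt; then 1 M HCl
Reagents that add atoms: methyltriphenylphosphonium bromide, C[P+](c1ccccc1)(c1ccccc1)c1ccccc1.[Br-]
Why: Wittig methylenation of the methyl ketone on the carboxylate salt; the stereocentre is β to the carboxylate and γ to the ketone and cannot enolise.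

Step 9
Reactants: 12 (3R)-6-methyl-3-(prop-1-en-2-yl)hept-6-enoic acid
Product: 14 (3S)-3-(iodomethyl)-2,6-dimethylhepta-1,6-diene, via Barton ester 13 (not isolated)
Conditions: 1-hydroxypyridine-2(1H)-thione, DCC, DMAP (cat.), CH2Cl2, 0 °C, dark; then CHI3 (2 equiv), tungsten lamp, rt
Reagents that add atoms: iodoform, IC(I)I
Why: Barton decarboxylative iodination (radical chain); iodine-atom transfer from excess iodoform should outrun 1,2-vinyl shift and cyclisation of the primary radical onto the remote alkene; the stereocentre is untouched and only its CIP descriptor changes (R to S).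

Step 10
Reactants: 14 (3S)-3-(iodomethyl)-2,6-dimethylhepta-1,6-diene; 8 (4S,8R,9S)-5-hydroxy-6-iodo-8,9-dimethyl-4-propyl-3,4,8,9-tetrahydro-2H,10H-benzo[1,2-b:3,4-b']dipyran-2,10-dione
Product: 16 (4S,8R,9S)-5-hydroxy-8,9-dimethyl-6-[(2R)-5-methyl-2-(prop-1-en-2-yl)hex-5-en-1-yl]-4-propyl-3,4,8,9-tetrahydro-2H,10H-benzo[1,2-b:3,4-b']dipyran-2,10-dione, via alkylzinc iodide 15 (not isolated)
Conditions: 14, activated Zn dust, LiCl, THF, 40 °C; then slow addition (1.6 equiv) to 8, Pd(OAc)2 (4 mol %), SPhos (8 mol %), THF, 25–40 °C
Reagents that add atoms: none
Why: Negishi C(sp2)–C(sp3) coupling; zinc insertion into the primary iodide gives a configurationally inert homoallylic organozinc, and Pd/biarylphosphine catalysts with slow addition are known to tolerate a free phenol, the aryl lactone and the ketone; the chain centre is not involved (descriptor returns to R by CIP priority only).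

Step 11
Reactants: 17 2-methylbut-3-en-2-ol
Product: 18 tert-butyl (2-methylbut-3-en-2-yl) carbonate
Conditions: n-BuLi (1.0 equiv), THF, −78 °C; then Boc2O, −78 °C to rt
Reagents that add atoms: di-tert-butyl dicarbonate, CC(C)(C)OC(=O)OC(=O)OC(C)(C)C
Why: acylation of the lithium alkoxide of a tertiary allylic alcohol; the tert-butyl carbonate is chosen so that the alkoxide released in step 12 is too hindered to open the aryl lactone.

Step 12
Reactants: 16 (4S,8R,9S)-5-hydroxy-8,9-dimethyl-6-[(2R)-5-methyl-2-(prop-1-en-2-yl)hex-5-en-1-yl]-4-propyl-3,4,8,9-tetrahydro-2H,10H-benzo[1,2-b:3,4-b']dipyran-2,10-dione; 18 tert-butyl (2-methylbut-3-en-2-yl) carbonate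
Product: 19 (4S,8R,9S)-8,9-dimethyl-5-[(2-methylbut-3-en-2-yl)oxy]-6-[(2R)-5-methyl-2-(prop-1-en-2-yl)hex-5-en-1-yl]-4-propyl-3,4,8,9-tetrahydro-2H,10H-benzo[1,2-b:3,4-b']dipyran-2,10-dione
Conditions: Pd(PPh3)4 (5 mol %), THF, 0 °C, short reaction time
Reagents that add atoms: none
Why: Tsuji–Trost O-allylation; the phenoxide attacks the more substituted terminus of the π-(1,1-dimethylallyl)palladium complex under kinetic control to give the tertiary aryl ether, a known way to such ethers; the phenol quenches the tert-butoxide as it forms, so the medium stays near neutral.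

Step 13
Reactants: 19 (4S,8R,9S)-8,9-dimethyl-5-[(2-methylbut-3-en-2-yl)oxy]-6-[(2R)-5-methyl-2-(prop-1-en-2-yl)hex-5-en-1-yl]-4-propyl-3,4,8,9-tetrahydro-2H,10H-benzo[1,2-b:3,4-b']dipyran-2,10-dione
Product: 21 (3S)-3-[(2R,3S,8R)-5-hydroxy-2,3-dimethyl-8-(3-methylbut-2-en-1-yl)-8-[(2R)-5-methyl-2-(prop-1-en-2-yl)hex-5-en-1-yl]-4,7-dioxo-3,4,7,8-tetrahydro-2H-chromen-6-yl]hexanoic acid, via dienone enol lactone 20 (not isolated)
Conditions: degassed toluene, 80–90 °C; then cool, LiOH·H2O (2.2 equiv), THF/H2O, 0 °C; 1 M HCl to pH 3
Reagents that add atoms: water, O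
Why: On heating, the aryl 1,1-dimethylallyl ether undergoes a concerted suprafacial [3,3] shift through a chair transition state in which the CH2 terminus of the allyl unit bonds to C6 of the tricycle, the O5–C bond breaks and C5 becomes a ketone, giving the 6,6-disubstituted cyclohexa-2,4-dienone 20 with a normal prenyl group. The closest known reaction type is the dearomatising aromatic Claisen rearrangement of aryl 1,1-dimethylallyl ethers onto an already substituted ortho carbon, as used to make caged xanthone dienones; no ring is closed, and the only ring change is the later hydrolytic opening of the lactone. The one new stereocentre, C6 of the tricycle (C8 of 21), is controlled by the C4 propyl centre: in the dihydrocoumarin the propyl group is pseudoaxial because of peri strain with the O5 substituent, the di-ortho-substituted ether must turn its C(Me)2 group out of the ring plane and should do so on the face away from propyl, and suprafacial delivery from that face gives 6R from 4S, which is the 8R configuration of 21. Site selectivity between C6 and C4a is needed: C6 lies between two oxygen-bearing carbons and is the more electron-rich and less hindered ortho carbon, whereas attack at C4a would build a quaternary centre beside the propyl methine. The rearrangement must also run forward rather than revert or lose the allyl unit: the doubly vinylogous ester of the dienone and the release of strain in the twisted tertiary ether favour 20, and a non-polar, acid-free medium disfavours ionisation. Hydroxide then opens the enol lactone of 20, a vinylogous anhydride and its most electrophilic carbonyl, by acyl–oxygen cleavage; this makes the sequence irreversible and releases the carboxylic acid and the enol OH at C5 of 21 in the tautomer hydrogen-bonded to C4=O. The base is consumed as it reacts (carboxylate and vinylogous-acid anion), so the C3–H of the cis-chromanone, then α to an anionic β-dicarbonyl system, should not be epimerised.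

## Compound list

1 | phloroglucinol (benzene-1,3,5-triol) | Oc1cc(O)cc(O)c1 | starting material
2 | ethyl 3-oxohexanoate | CCCC(=O)CC(=O)OCC | starting material
3 | 5,7-dihydroxy-4-propyl-2H-chromen-2-one | CCCC1=CC(=O)Oc2cc(O)cc(O)c12 | intermediate
4 | (E)-2-methylbut-2-enoyl chloride (tigloyl chloride) | C/C=C(\C)C(Cl)=O | starting material
5 | 5,7-dihydroxy-8-[(2E)-2-methylbut-2-enoyl]-4-propyl-2H-chromen-2-one | CCCC1=CC(=O)Oc2c(C(=O)/C(C)=C/C)c(O)cc(O)c12 | intermediate
6 | (8R,9S)-5-hydroxy-8,9-dimethyl-4-propyl-8,9-dihydro-2H,10H-benzo[1,2-b:3,4-b']dipyran-2,10-dione | CCCC1=CC(=O)Oc2c1c(O)cc1O[C@H](C)[C@H](C)C(=O)c21 | intermediate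
7 | (4S,8R,9S)-5-hydroxy-8,9-dimethyl-4-propyl-3,4,8,9-tetrahydro-2H,10H-benzo[1,2-b:3,4-b']dipyran-2,10-dione | CCC[C@H]1CC(=O)Oc2c1c(O)cc1O[C@H](C)[C@H](C)C(=O)c21 | intermediate
8 | (4S,8R,9S)-5-hydroxy-6-iodo-8,9-dimethyl-4-propyl-3,4,8,9-tetrahydro-2H,10H-benzo[1,2-b:3,4-b']dipyran-2,10-dione | CCC[C@H]1CC(=O)Oc2c1c(O)c(I)c1O[C@H](C)[C@H](C)C(=O)c21 | intermediate
9 | (4R)-limonene 1,2-oxide, cis/trans mixture | CC12OC1C[C@@H](CC2)C(C)=C | starting material
10 | (3R)-6-oxo-3-(prop-1-en-2-yl)heptanal | O=CC[C@@H](CCC(C)=O)C(C)=C | intermediate
11 | (3R)-6-oxo-3-(prop-1-en-2-yl)heptanoic acid | OC(=O)C[C@@H](CCC(C)=O)C(C)=C | intermediate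
12 | (3R)-6-methyl-3-(prop-1-en-2-yl)hept-6-enoic acid | OC(=O)C[C@@H](CCC(C)=C)C(C)=C | intermediate
13 | 2-thioxopyridin-1(2H)-yl (3R)-6-methyl-3-(prop-1-en-2-yl)hept-6-enoate (Barton ester) | S=C1C=CC=CN1OC(=O)C[C@@H](CCC(C)=C)C(C)=C | intermediate (not isolated)
14 | (3S)-3-(iodomethyl)-2,6-dimethylhepta-1,6-diene | IC[C@@H](CCC(C)=C)C(C)=C | intermediate
15 | iodo[(2S)-5-methyl-2-(prop-1-en-2-yl)hex-5-en-1-yl]zinc | I[Zn]C[C@@H](CCC(C)=C)C(C)=C | intermediate (not isolated)
16 | (4S,8R,9S)-5-hydroxy-8,9-dimethyl-6-[(2R)-5-methyl-2-(prop-1-en-2-yl)hex-5-en-1-yl]-4-propyl-3,4,8,9-tetrahydro-2H,10H-benzo[1,2-b:3,4-b']dipyran-2,10-dione | CCC[C@H]1CC(=O)Oc2c1c(O)c(C[C@@H](CCC(C)=C)C(C)=C)c1O[C@H](C)[C@H](C)C(=O)c21 | intermediate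
17 | 2-methylbut-3-en-2-ol | C=CC(C)(C)O | starting material
18 | tert-butyl (2-methylbut-3-en-2-yl) carbonate | C=CC(C)(C)OC(=O)OC(C)(C)C | intermediate
19 | (4S,8R,9S)-8,9-dimethyl-5-[(2-methylbut-3-en-2-yl)oxy]-6-[(2R)-5-methyl-2-(prop-1-en-2-yl)hex-5-en-1-yl]-4-propyl-3,4,8,9-tetrahydro-2H,10H-benzo[1,2-b:3,4-b']dipyran-2,10-dione | CCC[C@H]1CC(=O)Oc2c1c(OC(C)(C)C=C)c(C[C@@H](CCC(C)=C)C(C)=C)c1O[C@H](C)[C@H](C)C(=O)c21 | intermediate
20 | (4S,6R,8R,9S)-8,9-dimethyl-6-(3-methylbut-2-en-1-yl)-6-[(2R)-5-methyl-2-(prop-1-en-2-yl)hex-5-en-1-yl]-4-propyl-3,4,8,9-tetrahydro-2H-benzo[1,2-b:3,4-b']dipyran-2,5,10(6H)-trione | CCC[C@H]1CC(=O)OC2=C1C(=O)[C@](CC=C(C)C)(C[C@@H](CCC(C)=C)C(C)=C)C1=C2C(=O)[C@@H](C)[C@@H](C)O1 | intermediate (not isolated)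
21 | (3S)-3-[(2R,3S,8R)-5-hydroxy-2,3-dimethyl-8-(3-methylbut-2-en-1-yl)-8-[(2R)-5-methyl-2-(prop-1-en-2-yl)hex-5-en-1-yl]-4,7-dioxo-3,4,7,8-tetrahydro-2H-chromen-6-yl]hexanoic acid | C=C(C)CC[C@H](C[C@@]1(CC=C(C)C)C(=O)C([C@@H](CCC)CC(=O)O)=C(O)C2=C1O[C@H](C)[C@H](C)C2=O)C(=C)C | target

## Step count and risk

Total step count: 13. Longest linear sequence: 8 steps (1, 2, 3, 4, 5, 10, 12, 13) from phloroglucinol. No protecting group is used; the lactone masks the acid and the enol until the last operation.

**Step 13 (key step).** Three things may go wrong:
- Facial discrimination may be too weak. The relay from the propyl group acts only through the orientation of the ether, and the independent stereocentre in the C6 chain may work against it.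
- The hindered tertiary ether may fragment by loss of the allyl unit as a diene, returning the phenol, or the ether/dienone equilibrium may not lie far enough on the dienone side.
- Prolonged heating could let the dienone undergo intramolecular cycloaddition with a pendant alkene.

Fallback: the route leaves at 16 and uses catalyst control instead of the relay. Palladium-catalysed asymmetric dearomative C-prenylation of the phenol (Pd2(dba)3, one enantiomer of the DACH-phenyl bis(diphenylphosphinobenzoyl) ligand, carbonate 18, toluene, rt) lets the ortho carbon attack the unsubstituted terminus of the π-prenyl complex. This gives 20 directly, which is hydrolysed as in step 13 to 21. No new compound is made (F0).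

**Step 4.** The chromanone ketone may undergo competing 1,2-hydrosilylation, the aryl lactone may be over-reduced, and hydride delivery to the peri-hindered β-carbon may be slow. Fallback: the route leaves at 6 and accepts reduction of both carbonyl-conjugated sites with excess silane. This gives the 10-hydroxy chromanol F1 (configuration at the carbinol not controlled). Selective re-oxidation of its benzylic alcohol with MnO2 comes back at 7.

**Step 10.** Oxidative addition and transmetalation at the di-ortho-oxygenated aryl iodide may be slow, the organozinc may be protonated by the phenol, and β-hydride elimination would give the reduced arene. Fallback: the route leaves at 12 and 8 and bypasses 14 and 15. Acid 12 is converted into its N-hydroxyphthalimide ester F2 (N-hydroxyphthalimide, DIC, DMAP cat.). F2 is coupled with 8 by nickel-catalysed reductive decarboxylative arylation (NiBr2·glyme, 4,4′-di-tert-butyl-2,2′-bipyridine, Zn, DMA, rt), in which a primary alkyl radical is captured by aryl–nickel instead of a preformed organozinc being transmetalated. It comes back at 16.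

**Step 12.** C–O bond formation may fail at the hindered phenol, and palladium may re-ionise the product, leading to the linear prenyl ether or to C-allylation without stereocontrol. Fallback: the route leaves at 16 and builds the ether without a π-allyl intermediate. Copper-catalysed O-alkylation with 3-chloro-3-methylbut-1-yne (CuCl2 cat., DBU, MeCN, −5 °C) gives the 1,1-dimethylpropargyl ether F3. Semi-hydrogenation over Lindlar catalyst (quinoline, EtOAc) comes back at 19.

## Further compounds

F0 | step 13 | none | none
F1 | step 4 | (4S,8R,9R)-5,10-dihydroxy-8,9-dimethyl-4-propyl-3,4,9,10-tetrahydro-2H,8H-benzo[1,2-b:3,4-b']dipyran-2-one (10-hydroxy analogue of 7, mixture at C10) | CCC[C@H]1CC(=O)Oc2c1c(O)cc1O[C@H](C)[C@H](C)C(O)c21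
F2 | step 10 | 1,3-dioxoisoindolin-2-yl (3R)-6-methyl-3-(prop-1-en-2-yl)hept-6-enoate | O=C(C[C@@H](CCC(C)=C)C(C)=C)ON1C(=O)c2ccccc2C1=O
F3 | step 12 | (4S,8R,9S)-8,9-dimethyl-5-[(2-methylbut-3-yn-2-yl)oxy]-6-[(2R)-5-methyl-2-(prop-1-en-2-yl)hex-5-en-1-yl]-4-propyl-3,4,8,9-tetrahydro-2H,10H-benzo[1,2-b:3,4-b']dipyran-2,10-dione | CCC[C@H]1CC(=O)Oc2c1c(OC(C)(C)C#C)c(C[C@@H](CCC(C)=C)C(C)=C)c1O[C@H](C)[C@H](C)C(=O)c21
A1 | alternative 1 | (3S)-3-{(2R,3S)-5,7-dihydroxy-2,3-dimethyl-8-[(2R)-5-methyl-2-(prop-1-en-2-yl)hex-5-en-1-yl]-4-oxo-3,4-dihydro-2H-chromen-6-yl}hexanoic acid | CCC[C@@H](CC(=O)O)c1c(O)c(C[C@@H](CCC(C)=C)C(C)=C)c2O[C@H](C)[C@H](C)C(=O)c2c1O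
A2 | alternative 2 | regioisomeric (S)-dihydrocoumarin–(2R,3S)-chromanone with the lactone on the oxygen next to the future quaternary carbon and a 3-methylbut-2-enyl ether on the chelated oxygen | CCC[C@H]1CC(=O)Oc2c1c(OCC=C(C)C)c1C(=O)[C@@H](C)[C@@H](C)Oc1c2C[C@@H](CCC(C)=C)C(C)=C
A3 | alternative 2 | (8S)-epimer of 21 | C=C(C)CC[C@H](C[C@]1(CC=C(C)C)C(=O)C([C@@H](CCC)CC(=O)O)=C(O)C2=C1O[C@H](C)[C@H](C)C2=O)C(=C)C
A4 | alternative 3 | (3S)-3-[(2R,3S)-5-hydroxy-2,3-dimethyl-8,8-bis(3-methylbut-2-en-1-yl)-4,7-dioxo-3,4,7,8-tetrahydro-2H-chromen-6-yl]hexanoic acid | CC(C)=CCC1(CC=C(C)C)C(=O)C([C@@H](CCC)CC(=O)O)=C(O)C2=C1O[C@H](C)[C@H](C)C2=O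
A5 | alternative 3 | (3S)-3-[(2R,3S,8R)-5-hydroxy-2,3-dimethyl-8-(3-methylbut-2-en-1-yl)-4,7-dioxo-8-[(2R)-5-oxo-2-(prop-1-en-2-yl)hexyl]-3,4,7,8-tetrahydro-2H-chromen-6-yl]hexanoic acid | CC(=O)CC[C@H](C[C@@]1(CC=C(C)C)C(=O)C([C@@H](CCC)CC(=O)O)=C(O)C2=C1O[C@H](C)[C@H](C)C2=O)C(=C)C
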